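## Plan

1. Retrosynthesis: the bond between the side-chain carbinol carbon and C-2 of the oxane ring is cut first, at the ketone oxidation level (dienoyl thioester plus 2-stannyl oxane). The polyene half is then cut at the two diene single bonds (Heck couplings) and at the Z-trisubstituted alkene (iodo-Wittig). The oxane half is cut at its ring C–O bond (lactonisation) and at two chain C–C bonds (acetate Claisen, propionate aldol).
2. Forward: (a) the dihydropyranone ring is closed by metathesis and masked as its isopropyl acetal; (b) the polyene thioester is grown linearly from a C4 bromo alcohol and joined to (a); (c) the oxane ring arises by lactonisation of a syn,syn-diol ester and is converted into the anomeric stannane. Fragments (b) and (c) are then united, followed by acetal to lactone, ketone to carbinol, and desilylation.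
3. Stereochemistry: the lactone centre comes from (S)-epichlorohydrin and the chain methyl centre from (S)-3-bromo-2-methylpropan-1-ol. Oxane C-5/C-6 come from an Evans syn aldol, C-4 from a 1,3-syn reduction, and C-2 from SN2 stannylation followed by retentive coupling. The carbinol comes from chelation-controlled reduction.
4. Alkene geometries come from syn-carboalumination, two Heck reactions, a Z-selective iodo-Wittig reaction and (E)-crotonaldehyde.
5. Enabling feature: oxane C-2 is flanked by the ring oxygen. Its C–Sn bond is therefore configurationally stable and transfers with retention, the derived 2-acyl oxane is thermodynamically 2,6-cis, and the ring oxygen together with the exocyclic C=O forms the five-membered zinc chelate that fixes the carbinol.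

Key step: step 22

Remark (assumption): (S)-epichlorohydrin, (S)-3-bromo-2-methylpropan-1-ol, (S)-4-benzyl-3-propionyloxazolidin-2-one and (E)-crotonaldehyde are taken as commercial single isomers. The acetal carbon of the masked lactone is carried as an anomer mixture because it is removed in step 23.

## Route

Step 1
Reactants: 1 (S)-epichlorohydrin
Product: 2 (S)-1-chloropent-4-en-2-ol
Conditions: CH2=CHMgBr, CuI (10 mol %), THF, −40 °C; aq. NH4Cl
Reagents that add atoms: vinylmagnesium bromide (C=C[Mg]Br)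
Why: Copper-catalysed Grignard opening of an epoxide (SN2 at the unsubstituted CH2) is faster than attack at C–Cl, so the C–O stereocentre of 1 is carried over untouched.

Step 2
Reactants: 2 (S)-1-chloropent-4-en-2-ol
Product: 4 (S)-hexa-1,5-dien-3-ol, via (S)-2-allyloxirane 3 (not isolated)
Conditions: Me3S+ I− (4 equiv), n-BuLi (3.9 equiv), THF, −20 °C → rt
Reagents that add atoms: trimethylsulfonium iodide (C[S+](C)C.[I-])
Why: Sulfonium-ylide homologation of an epoxide to an allylic alcohol (Corey–Chaykovsky reagent in excess): the ylide closes the chlorohydrin to 3, opens it at CH2, and a further equivalent eliminates dimethyl sulfide from the β-alkoxy sulfonium salt, none of which touches the stereocentre.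

Step 3
Reactants: 4 (S)-hexa-1,5-dien-3-ol
Product: 5 (S)-hexa-1,5-dien-3-yl acrylate
Conditions: CH2=CHCOCl, Et3N, DMAP (cat.), CH2Cl2, 0 °C
Reagents that add atoms: acryloyl chloride (C=CC(=O)Cl)
Why: Standard O-acylation of a secondary alcohol by an acid chloride with amine base.

Step 4
Reactants: 5 (S)-hexa-1,5-dien-3-yl acrylate
Product: 6 (S)-6-vinyl-5,6-dihydro-2H-pyran-2-one
Conditions: second-generation Grubbs catalyst (3 mol %), CH2Cl2 (0.01 M), 40 °C
Reagents that add atoms: none
Why: Ring-closing metathesis: the unhindered allyl terminus initiates and closes on the acrylate to the six-membered enoate, whereas the branched vinyl group on the carbinol carbon is slow to react and remains as the later Heck handle.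

Step 5
Reactants: 6 (S)-6-vinyl-5,6-dihydro-2H-pyran-2-one
Product: 8 (6S)-2-isopropoxy-6-vinyl-5,6-dihydro-2H-pyran (anomer mixture), via lactol 7 (not isolated)
Conditions: iBu2AlH, CH2Cl2, −78 °C; aq. potassium sodium tartrate; crude lactol, i-PrOH, PPTS (cat.), rt
Reagents that add atoms: propan-2-ol (CC(C)O)
Why: Half-reduction of a lactone at low temperature followed by acid-catalysed acetalisation through the allylic oxocarbenium ion; the acetal masks the 6-alkenyl lactone, which would otherwise behave as an allylic carboxylate towards zerovalent palladium in steps 14 and 22.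

Step 6
Reactants: 9 (S)-3-bromo-2-methylpropan-1-ol
Product: 10 (S)-(3-bromo-2-methylpropoxy)(tert-butyl)dimethylsilane
Conditions: TBSCl, imidazole, CH2Cl2, rt
Reagents that add atoms: tert-butyldimethylsilyl chloride (CC(C)(C)[Si](C)(C)Cl)
Why: Silyl ether formation at the primary alcohol keeps it inert in the following basic and organometallic steps.

Step 7
Reactants: 10 (S)-(3-bromo-2-methylpropoxy)(tert-butyl)dimethylsilane
Product: 11 (R)-tert-butyldimethyl[(2-methylpent-4-yn-1-yl)oxy]silane
Conditions: LiC≡CH·H2NCH2CH2NH2, DMSO, 0 °C → rt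
Reagents that add atoms: lithium acetylide–ethylenediamine complex ([Li+].[C-]#C.NCCN)
Why: SN2 alkylation of acetylide by a primary bromide in a dipolar aprotic solvent; the adjacent stereocentre is not involved (the descriptor changes only through priorities).

Step 8
Reactants: 11 (R)-tert-butyldimethyl[(2-methylpent-4-yn-1-yl)oxy]silane
Product: 13 (R,E)-tert-butyl[(5-iodo-2,4-dimethylpent-4-en-1-yl)oxy]dimethylsilane, via alkenyl(dimethyl)alane 12 (not isolated)
Conditions: AlMe3 (2.5 equiv), Cp2ZrCl2 (0.25 equiv), CH2Cl2, 0 °C → rt; then I2, THF, −30 → 0 °C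
Reagents that add atoms: trimethylaluminium (C[Al](C)C); iodine (II)
Why: Negishi zirconium-catalysed carboalumination adds methyl and aluminium syn across the terminal alkyne with aluminium at the terminus, and iodinolysis with retention gives the E-configured trisubstituted alkenyl iodide.

Step 9
Reactants: 13 (R,E)-tert-butyl[(5-iodo-2,4-dimethylpent-4-en-1-yl)oxy]dimethylsilane
Product: 14 (2E,4E,7R)-8-(tert-butyldimethylsilyloxy)-5,7-dimethylocta-2,4-dienoic acid
Conditions: acrylic acid, Pd(OAc)2 (5 mol %), Bu4NCl, K2CO3, DMF, 45 °C; aq. citric acid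
Reagents that add atoms: acrylic acid (C=CC(=O)O)
Why: Heck reaction under Jeffery conditions: syn carbopalladation of the acrylate and syn β-hydride elimination give the new E alkene while the alkenyl iodide geometry is retained.

Step 10
Reactants: 14 (2E,4E,7R)-8-(tert-butyldimethylsilyloxy)-5,7-dimethylocta-2,4-dienoic acid
Product: 15 S-phenyl (2E,4E,7R)-8-(tert-butyldimethylsilyloxy)-5,7-dimethylocta-2,4-dienethioate
Conditions: PhSH, DCC, DMAP (cat.), CH2Cl2, 0 °C
Reagents that add atoms: benzenethiol (Sc1ccccc1)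
Why: Steglich-type carbodiimide thioesterification installs the acyl donor needed for step 22 before any lactone equivalent is present.

Step 11
Reactants: 15 S-phenyl (2E,4E,7R)-8-(tert-butyldimethylsilyloxy)-5,7-dimethylocta-2,4-dienethioate
Product: 16 S-phenyl (2E,4E,7R)-8-hydroxy-5,7-dimethylocta-2,4-dienethioate
Conditions: HF·pyridine, pyridine, THF, 0 °C → rt
Reagents that add atoms: none
Why: Fluoride cleavage of the primary silyl ether under buffered conditions that leave the thioester and the diene untouched.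

Step 12
Reactants: 16 S-phenyl (2E,4E,7R)-8-hydroxy-5,7-dimethylocta-2,4-dienethioate
Product: 17 S-phenyl (2E,4E,7R)-5,7-dimethyl-8-oxoocta-2,4-dienethioate
Conditions: Dess–Martin periodinane, NaHCO3, CH2Cl2, 0 °C → rt; used directly
Reagents that add atoms: none
Why: Dess–Martin oxidation under bicarbonate buffer should give the α-methyl aldehyde without epimerisation.

Step 13
Reactants: 17 S-phenyl (2E,4E,7R)-5,7-dimethyl-8-oxoocta-2,4-dienethioate
Product: 18 S-phenyl (2E,4E,7R,8Z)-9-iodo-5,7-dimethyldeca-2,4,8-trienethioate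
Conditions: EtPPh3I, n-BuLi, THF, rt; I2, −78 °C; NaN(SiMe3)2, −78 → −20 °C; then 17, −78 °C
Reagents that add atoms: ethyltriphenylphosphonium iodide (CC[P+](c1ccccc1)(c1ccccc1)c1ccccc1.[I-]); iodine (II)
Why: Wittig olefination with the α-iodo ylide (Stork–Zhao type) proceeds through the kinetically favoured cis-oxaphosphetane and should place iodine cis to the chain (Z), at −78 °C where the aldehyde reacts far faster than the thioester.

Step 14
Reactants: 18 S-phenyl (2E,4E,7R,8Z)-9-iodo-5,7-dimethyldeca-2,4,8-trienethioate; 8 (6S)-2-isopropoxy-6-vinyl-5,6-dihydro-2H-pyran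
Product: 19 S-phenyl (2E,4E,7R,8Z,10E)-11-[(2S)-6-isopropoxy-3,6-dihydro-2H-pyran-2-yl]-5,7,9-trimethylundeca-2,4,8,10-tetraenethioate
Conditions: Pd(OAc)2 (10 mol %), Bu4NCl, NaHCO3, DMF, 40 °C
Reagents that add atoms: none
Why: Heck coupling (Jeffery conditions) of the alkenyl iodide with the terminal vinyl group: retention at the Z iodide and syn β-hydride elimination towards the new chain carbon should give the E,Z-diene, the allylic acetal oxygen being a poor leaving group for palladium.

Step 15
Reactants: 20 (S)-4-benzyl-3-propionyloxazolidin-2-one; 21 (E)-but-2-enal (crotonaldehyde)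
Product: 23 (S)-4-benzyl-3-[(2S,3R,4E)-3-hydroxy-2-methylhex-4-enoyl]oxazolidin-2-one, via Z-boron enolate 22 (not isolated)
Conditions: Bu2BOTf, iPr2NEt, CH2Cl2, −78 → 0 °C; 21, −78 → 0 °C; pH 7 buffer, MeOH, H2O2
Reagents that add atoms: none
Why: Evans syn aldol: the Z-boron enolate reacts through a Zimmerman–Traxler chair on the face opposite the benzyl group, setting the 2S,3R syn pair that becomes oxane C-5 and C-6.

Step 16
Reactants: 23 (S)-4-benzyl-3-[(2S,3R,4E)-3-hydroxy-2-methylhex-4-enoyl]oxazolidin-2-one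
Product: 24 (2S,3R,4E)-3-hydroxy-N-methoxy-N,2-dimethylhex-4-enamide
Conditions: MeNHOMe·HCl, AlMe3, CH2Cl2, −20 → 0 °C; aq. HCl work-up
Reagents that add atoms: N,O-dimethylhydroxylamine hydrochloride (CNOC.Cl)
Why: Aluminium-amide transamination (Weinreb amide formation) releases the auxiliary and provides an acyl group that stops at the ketone stage.

Step 17
Reactants: 24 (2S,3R,4E)-3-hydroxy-N-methoxy-N,2-dimethylhex-4-enamide
Product: 25 ethyl (4S,5R,6E)-5-hydroxy-4-methyl-3-oxooct-6-enoate
Conditions: EtOAc, LiN(iPr)2 (3.5 equiv each), THF, −78 °C; then 24, −78 → −40 °C; aq. NH4Cl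
Reagents that add atoms: ethyl acetate (CCOC(C)=O)
Why: Claisen-type acylation of the ester enolate by the Weinreb amide via a stable chelated tetrahedral intermediate; excess enolate covers the free hydroxyl and the acidic product.

Step 18
Reactants: 25 ethyl (4S,5R,6E)-5-hydroxy-4-methyl-3-oxooct-6-enoate
Product: 27 (4S,5R,6R)-4-hydroxy-5-methyl-6-[(E)-prop-1-enyl]tetrahydro-2H-pyran-2-one, via syn-diol ester 26 (not isolated)
Conditions: Et2BOMe, NaBH4, THF/MeOH (4:1), −78 °C; AcOH, MeOH co-evaporation; then PPTS (cat.), toluene, 60 °C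
Reagents that add atoms: none
Why: Narasaka–Prasad reduction: the diethylboron chelate of the β-hydroxy ketone is attacked axially by external hydride to give the 1,3-syn diol (new centre = oxane C-4, all-syn triad), and mild acid then closes the δ-lactone through the allylic hydroxyl.

Step 19
Reactants: 27 (4S,5R,6R)-4-hydroxy-5-methyl-6-[(E)-prop-1-enyl]tetrahydro-2H-pyran-2-one
Product: 28 (4S,5S,6R)-4-(tert-butyldimethylsilyloxy)-5-methyl-6-[(E)-prop-1-enyl]tetrahydro-2H-pyran-2-one
Conditions: TBSOTf, 2,6-lutidine, CH2Cl2, −78 °C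
Reagents that add atoms: tert-butyldimethylsilyl triflate (CC(C)(C)[Si](C)(C)OS(=O)(=O)C(F)(F)F)
Why: Silylation of the hindered secondary alcohol with the silyl triflate and a non-nucleophilic base at low temperature avoids β-elimination of the lactone (the descriptor at C-5 changes only through priorities).

Step 20
Reactants: 28 (4S,5S,6R)-4-(tert-butyldimethylsilyloxy)-5-methyl-6-[(E)-prop-1-enyl]tetrahydro-2H-pyran-2-one
Product: 29 (4S,5S,6R)-4-(tert-butyldimethylsilyloxy)-5-methyl-6-[(E)-prop-1-enyl]tetrahydro-2H-pyran-2-ol (anomer mixture)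
Conditions: iBu2AlH, CH2Cl2, −78 °C; aq. potassium sodium tartrate
Reagents that add atoms: none
Why: Half-reduction of the δ-lactone at −78 °C stops at the stable aluminium hemiacetal and gives the lactol on work-up.

Step 21
Reactants: 29 (4S,5S,6R)-4-(tert-butyldimethylsilyloxy)-5-methyl-6-[(E)-prop-1-enyl]tetrahydro-2H-pyran-2-ol
Product: 31 tributyl[(2S,4S,5S,6R)-4-(tert-butyldimethylsilyloxy)-5-methyl-6-[(E)-prop-1-enyl]tetrahydro-2H-pyran-2-yl]stannane (tin equatorial, cis to propenyl), via axial anomeric chloride 30 (not isolated)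
Conditions: ClC(NMe2)=CMe2, CH2Cl2, 0 °C; evaporate; Bu3SnLi (from Bu3SnH and LiN(iPr)2), THF, −78 °C
Reagents that add atoms: tributyltin hydride (CCCC[SnH](CCCC)CCCC)
Why: Neutral chlorination of the lactol with the α-chloroenamine should give mainly the axial anomeric chloride (anomeric effect), and SN2 displacement by Bu3SnLi with inversion, the known route to equatorial 2-deoxyglycosyl stannanes, places tin cis to the C-6 propenyl group.

Step 22
Reactants: 31 tributyl[(2S,4S,5S,6R)-4-(tert-butyldimethylsilyloxy)-5-methyl-6-[(E)-prop-1-enyl]tetrahydro-2H-pyran-2-yl]stannane; 19 S-phenyl (2E,4E,7R,8Z,10E)-11-[(2S)-6-isopropoxy-3,6-dihydro-2H-pyran-2-yl]-5,7,9-trimethylundeca-2,4,8,10-tetraenethioate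
Product: 32 (2E,4E,7R,8Z,10E)-1-[(2R,4S,5S,6R)-4-(tert-butyldimethylsilyloxy)-5-methyl-6-[(E)-prop-1-enyl]tetrahydro-2H-pyran-2-yl]-11-[(2S)-6-isopropoxy-3,6-dihydro-2H-pyran-2-yl]-5,7,9-trimethylundeca-2,4,8,10-tetraen-1-one
Conditions: Pd2(dba)3 (5 mol %), JackiePhos (20 mol %), CuCl (1.5 equiv), degassed 1,4-dioxane, 90 °C
Reagents that add atoms: none
Why: Zerovalent palladium adds oxidatively to the C(acyl)–S bond of 19, CuCl captures the thiolate and mediates transfer of the oxane C-2 carbon from tin to palladium through a closed transition state with retention, and reductive elimination from the acyl(alkyl)palladium gives the ketone. The closest known reaction type is the stereoretentive Stille/Liebeskind–Srogl acylation of configurationally stable anomeric (α-alkoxy) stannanes. No ring is closed. No new stereocentre is formed, but the configuration at oxane C-2 is fixed here: it is carried over from the equatorial C–Sn bond of 31, and because this carbon is now α to a ketone and the equatorial 2,6-cis arrangement is the thermodynamic one, any axial epimer would converge on 32 on brief treatment with mild base. The step needs transfer of the secondary oxanyl group in preference to butyl (secured by the α-oxygen), reductive elimination faster than β-hydride elimination towards the ring CH2 (bulky electron-poor biarylphosphine) and oxidative addition only at the thioester (the lactone is masked as an acetal and all other C–O bonds are ethers). The ketone oxidation level installed here is the helper for step 24, where the ring oxygen and this carbonyl chelate zinc.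

Step 23
Reactants: 32 the acetal ketone from step 22
Product: 34 (6S)-6-[(1E,3Z,5R,7E,9E)-11-[(2R,4S,5S,6R)-4-(tert-butyldimethylsilyloxy)-5-methyl-6-[(E)-prop-1-enyl]tetrahydro-2H-pyran-2-yl]-3,5,7-trimethyl-11-oxoundeca-1,3,7,9-tetraenyl]-5,6-dihydro-2H-pyran-2-one, via lactol ketone 33 (not isolated)
Conditions: PPTS, acetone/H2O (4:1), rt; then MnO2, CH2Cl2, rt
Reagents that add atoms: water (O)
Why: Mild acid hydrolysis of the allylic acetal and selective MnO2 oxidation of the allylic lactol regenerate the unsaturated δ-lactone while the side-chain carbon is still a ketone and no other hydroxyl is free.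

Step 24
Reactants: 34 the lactone ketone from step 23
Product: 35 (6S)-6-[(1E,3Z,5R,7E,9E,11S)-11-[(2R,4S,5S,6R)-4-(tert-butyldimethylsilyloxy)-5-methyl-6-[(E)-prop-1-enyl]tetrahydro-2H-pyran-2-yl]-11-hydroxy-3,5,7-trimethylundeca-1,3,7,9-tetraenyl]-5,6-dihydro-2H-pyran-2-one
Conditions: Zn(BH4)2, Et2O, −30 °C; aq. NH4Cl
Reagents that add atoms: none
Why: Chelation-controlled (Cram-chelate) 1,2-reduction: zinc bridges the ketone oxygen and the ring oxygen, hydride enters from the side of the oxane C-2 hydrogen and should give the anti (S) carbinol, and Zn(BH4)2 at low temperature leaves the lactone and the dienes alone.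

Step 25
Reactants: 35 the silyl-protected carbinol from step 24
Product: 36 target, (6S)-6-[(1E,3Z,5R,7E,9E,11S)-11-hydroxy-11-[(2R,4S,5R,6R)-4-hydroxy-5-methyl-6-[(E)-prop-1-enyl]tetrahydro-2H-pyran-2-yl]-3,5,7-trimethylundeca-1,3,7,9-tetraenyl]-5,6-dihydro-2H-pyran-2-one
Conditions: HF·pyridine, pyridine, THF, 0 °C → rt
Reagents that add atoms: none
Why: Buffered fluoride desilylation of the secondary silyl ether, conditions under which the dienyl carbinol and the unsaturated lactone should be stable.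

## Compound list

1 | (S)-epichlorohydrin [(S)-2-(chloromethyl)oxirane] | ClC[C@@H]1CO1 | starting material
2 | (S)-1-chloropent-4-en-2-ol | ClC[C@@H](O)CC=C | intermediate
3 | (S)-2-allyloxirane | C=CC[C@H]1CO1 | intermediate
4 | (S)-hexa-1,5-dien-3-ol | C=C[C@@H](O)CC=C | intermediate
5 | (S)-hexa-1,5-dien-3-yl acrylate | C=CC(=O)O[C@H](C=C)CC=C | intermediate
6 | (S)-6-vinyl-5,6-dihydro-2H-pyran-2-one | C=C[C@@H]1CC=CC(=O)O1 | intermediate
7 | (6S)-6-vinyl-5,6-dihydro-2H-pyran-2-ol (anomer mixture) | C=C[C@@H]1CC=CC(O)O1 | intermediate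
8 | (6S)-2-isopropoxy-6-vinyl-5,6-dihydro-2H-pyran (anomer mixture) | C=C[C@@H]1CC=CC(OC(C)C)O1 | intermediate
9 | (S)-3-bromo-2-methylpropan-1-ol | BrC[C@@H](C)CO | starting material
10 | (S)-(3-bromo-2-methylpropoxy)(tert-butyl)dimethylsilane | BrC[C@@H](C)CO[Si](C)(C)C(C)(C)C | intermediate
11 | (R)-tert-butyldimethyl[(2-methylpent-4-yn-1-yl)oxy]silane | C#CC[C@@H](C)CO[Si](C)(C)C(C)(C)C | intermediate
12 | [(1E,4R)-5-(tert-butyldimethylsilyloxy)-2,4-dimethylpent-1-en-1-yl]dimethylalane | C[Al](C)/C=C(\C)C[C@@H](C)CO[Si](C)(C)C(C)(C)C | intermediate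
13 | (R,E)-tert-butyl[(5-iodo-2,4-dimethylpent-4-en-1-yl)oxy]dimethylsilane | I/C=C(\C)C[C@@H](C)CO[Si](C)(C)C(C)(C)C | intermediate
14 | (2E,4E,7R)-8-(tert-butyldimethylsilyloxy)-5,7-dimethylocta-2,4-dienoic acid | OC(=O)/C=C/C=C(\C)C[C@@H](C)CO[Si](C)(C)C(C)(C)C | intermediate
15 | S-phenyl (2E,4E,7R)-8-(tert-butyldimethylsilyloxy)-5,7-dimethylocta-2,4-dienethioate | O=C(Sc1ccccc1)/C=C/C=C(\C)C[C@@H](C)CO[Si](C)(C)C(C)(C)C | intermediate
16 | S-phenyl (2E,4E,7R)-8-hydroxy-5,7-dimethylocta-2,4-dienethioate | O=C(Sc1ccccc1)/C=C/C=C(\C)C[C@@H](C)CO | intermediate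
17 | S-phenyl (2E,4E,7R)-5,7-dimethyl-8-oxoocta-2,4-dienethioate | O=C(Sc1ccccc1)/C=C/C=C(\C)C[C@@H](C)C=O | intermediate
18 | S-phenyl (2E,4E,7R,8Z)-9-iodo-5,7-dimethyldeca-2,4,8-trienethioate | O=C(Sc1ccccc1)/C=C/C=C(\C)C[C@@H](C)/C=C(C)\I | intermediate
19 | S-phenyl (2E,4E,7R,8Z,10E)-11-[(2S)-6-isopropoxy-3,6-dihydro-2H-pyran-2-yl]-5,7,9-trimethylundeca-2,4,8,10-tetraenethioate (acetal anomers) | O=C(Sc1ccccc1)/C=C/C=C(\C)C[C@@H](C)/C=C(C)\C=C\[C@@H]1CC=CC(OC(C)C)O1 | intermediate
20 | (S)-4-benzyl-3-propionyloxazolidin-2-one | CCC(=O)N1[C@@H](Cc2ccccc2)COC1=O | starting material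
21 | (E)-but-2-enal (crotonaldehyde) | C/C=C/C=O | starting material
22 | dibutylboron Z-enolate of 20 | C/C=C(\OB(CCCC)CCCC)N1[C@@H](Cc2ccccc2)COC1=O | intermediate
23 | (S)-4-benzyl-3-[(2S,3R,4E)-3-hydroxy-2-methylhex-4-enoyl]oxazolidin-2-one | C/C=C/[C@@H](O)[C@H](C)C(=O)N1[C@@H](Cc2ccccc2)COC1=O | intermediate
24 | (2S,3R,4E)-3-hydroxy-N-methoxy-N,2-dimethylhex-4-enamide | C/C=C/[C@@H](O)[C@H](C)C(=O)N(C)OC | intermediate
25 | ethyl (4S,5R,6E)-5-hydroxy-4-methyl-3-oxooct-6-enoate | C/C=C/[C@@H](O)[C@H](C)C(=O)CC(=O)OCC | intermediate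
26 | ethyl (3S,4R,5R,6E)-3,5-dihydroxy-4-methyloct-6-enoate (all-syn) | C/C=C/[C@@H](O)[C@H](C)[C@@H](O)CC(=O)OCC | intermediate
27 | (4S,5R,6R)-4-hydroxy-5-methyl-6-[(E)-prop-1-enyl]tetrahydro-2H-pyran-2-one | C/C=C/[C@H]1OC(=O)C[C@H](O)[C@H]1C | intermediate
28 | (4S,5S,6R)-4-(tert-butyldimethylsilyloxy)-5-methyl-6-[(E)-prop-1-enyl]tetrahydro-2H-pyran-2-one | C/C=C/[C@H]1OC(=O)C[C@H](O[Si](C)(C)C(C)(C)C)[C@H]1C | intermediate
29 | (4S,5S,6R)-4-(tert-butyldimethylsilyloxy)-5-methyl-6-[(E)-prop-1-enyl]tetrahydro-2H-pyran-2-ol (anomer mixture) | C/C=C/[C@H]1OC(O)C[C@H](O[Si](C)(C)C(C)(C)C)[C@H]1C | intermediate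
30 | (2R,4S,5S,6R)-2-chloro-4-(tert-butyldimethylsilyloxy)-5-methyl-6-[(E)-prop-1-enyl]tetrahydro-2H-pyran (chlorine axial, trans to propenyl) | C/C=C/[C@H]1O[C@H](Cl)C[C@H](O[Si](C)(C)C(C)(C)C)[C@H]1C | intermediate
31 | tributyl[(2S,4S,5S,6R)-4-(tert-butyldimethylsilyloxy)-5-methyl-6-[(E)-prop-1-enyl]tetrahydro-2H-pyran-2-yl]stannane (tin equatorial, cis to propenyl) | C/C=C/[C@H]1O[C@@H]([Sn](CCCC)(CCCC)CCCC)C[C@H](O[Si](C)(C)C(C)(C)C)[C@H]1C | intermediate
32 | (2E,4E,7R,8Z,10E)-1-[(2R,4S,5S,6R)-4-(tert-butyldimethylsilyloxy)-5-methyl-6-[(E)-prop-1-enyl]tetrahydro-2H-pyran-2-yl]-11-[(2S)-6-isopropoxy-3,6-dihydro-2H-pyran-2-yl]-5,7,9-trimethylundeca-2,4,8,10-tetraen-1-one | C/C=C/[C@H]1O[C@@H](C(=O)/C=C/C=C(\C)C[C@@H](C)/C=C(C)\C=C\[C@@H]2CC=CC(OC(C)C)O2)C[C@H](O[Si](C)(C)C(C)(C)C)[C@H]1C | intermediate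
33 | lactol corresponding to 32 (6-hydroxy-3,6-dihydro-2H-pyran-2-yl in place of the isopropyl acetal) | C/C=C/[C@H]1O[C@@H](C(=O)/C=C/C=C(\C)C[C@@H](C)/C=C(C)\C=C\[C@@H]2CC=CC(O)O2)C[C@H](O[Si](C)(C)C(C)(C)C)[C@H]1C | intermediate
34 | (6S)-6-[(1E,3Z,5R,7E,9E)-11-[(2R,4S,5S,6R)-4-(tert-butyldimethylsilyloxy)-5-methyl-6-[(E)-prop-1-enyl]tetrahydro-2H-pyran-2-yl]-3,5,7-trimethyl-11-oxoundeca-1,3,7,9-tetraenyl]-5,6-dihydro-2H-pyran-2-one | C/C=C/[C@H]1O[C@@H](C(=O)/C=C/C=C(\C)C[C@@H](C)/C=C(C)\C=C\[C@@H]2CC=CC(=O)O2)C[C@H](O[Si](C)(C)C(C)(C)C)[C@H]1C | intermediate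
35 | (6S)-6-[(1E,3Z,5R,7E,9E,11S)-11-[(2R,4S,5S,6R)-4-(tert-butyldimethylsilyloxy)-5-methyl-6-[(E)-prop-1-enyl]tetrahydro-2H-pyran-2-yl]-11-hydroxy-3,5,7-trimethylundeca-1,3,7,9-tetraenyl]-5,6-dihydro-2H-pyran-2-one | C/C=C/[C@H]1O[C@@H]([C@@H](O)/C=C/C=C(\C)C[C@@H](C)/C=C(C)\C=C\[C@@H]2CC=CC(=O)O2)C[C@H](O[Si](C)(C)C(C)(C)C)[C@H]1C | intermediate
36 | (6S)-6-[(1E,3Z,5R,7E,9E,11S)-11-hydroxy-11-[(2R,4S,5R,6R)-4-hydroxy-5-methyl-6-[(E)-prop-1-enyl]tetrahydro-2H-pyran-2-yl]-3,5,7-trimethylundeca-1,3,7,9-tetraenyl]-5,6-dihydro-2H-pyran-2-one | C/C=C/[C@H]1O[C@@H]([C@@H](O)/C=C/C=C(\C)C[C@@H](C)/C=C(C)\C=C\[C@@H]2CC=CC(=O)O2)C[C@H](O)[C@H]1C | target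

## Step count and risks

Total: 25 steps. Longest linear sequence: 13 steps (steps 6–14, then 22–25).

Steps most likely to fail:

1. Step 22. Transfer of the hindered secondary carbon from tin to palladium may be slow, so that β-hydride elimination to the enol ether or thermal isomerisation of the Z,E-diene at 90 °C outruns coupling. Fallback (sets out from 19 and 31, returns at 32): thioester 19 would be reduced with Et3SiH and palladium on carbon (Fukuyama reduction) to the dienal F1. Tin–lithium exchange on 31 (n-BuLi, THF, −78 °C) would give the equatorial 2-lithio-oxane F2, which is configurationally stable at this temperature. Its addition to the dienal would give the carbinol mixture F3 (both configurations at the new centre), and Dess–Martin oxidation would then give ketone 32.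

2. Step 21. The chloride may anomerise (its axial form is syn-axial to the silyloxy group) or eliminate to the enol ether, so that tin is introduced with eroded configurational purity or in low conversion. Fallback (sets out from 29, returns at 32 and by-passes 31): lactol 29 with PhSO2H and CaCl2 in CH2Cl2 would give the 2-(phenylsulfonyl)oxane F4. Deprotonation (LiN(iPr)2, THF, −78 °C) would give the α-sulfonyl carbanion F5, and acylation with thioester 19 would give the α-sulfonyl ketone F6. Reductive desulfonylation with aluminium amalgam (THF/H2O) would give ketone 32, the configuration at oxane C-2 then being set by protonation and equilibration to the equatorial epimer.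

3. Step 14. β-Hydride elimination may go towards the allylic C–H next to the ring oxygen (enol ether formation), or the double bond may migrate, or Z geometry at the trisubstituted alkene may be lost. Fallback (sets out from 8, returns at 19): cross-metathesis of 8 with vinylboronic acid pinacol ester (second-generation Hoveyda–Grubbs catalyst, CH2Cl2, 40 °C) would give the E-alkenylboronate F7. Suzuki–Miyaura coupling with iodide 18 (Pd(PPh3)4, Tl2CO3, THF/H2O, rt) would give 19 with both geometries fixed by the partners.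

Further compounds

F1 | step 22 | (2E,4E,7R,8Z,10E)-11-[(2S)-6-isopropoxy-3,6-dihydro-2H-pyran-2-yl]-5,7,9-trimethylundeca-2,4,8,10-tetraenal | O=C/C=C/C=C(\C)C[C@@H](C)/C=C(C)\C=C\[C@@H]1CC=CC(OC(C)C)O1
F2 | step 22 | [(2S,4S,5S,6R)-4-(tert-butyldimethylsilyloxy)-5-methyl-6-[(E)-prop-1-enyl]tetrahydro-2H-pyran-2-yl]lithium (lithium equatorial) | C/C=C/[C@H]1O[C@@H]([Li])C[C@H](O[Si](C)(C)C(C)(C)C)[C@H]1C
F3 | step 22 | (2E,4E,7R,8Z,10E)-1-[(2R,4S,5S,6R)-4-(tert-butyldimethylsilyloxy)-5-methyl-6-[(E)-prop-1-enyl]tetrahydro-2H-pyran-2-yl]-11-[(2S)-6-isopropoxy-3,6-dihydro-2H-pyran-2-yl]-5,7,9-trimethylundeca-2,4,8,10-tetraen-1-ol (both carbinol epimers) | C/C=C/[C@H]1O[C@@H](C(O)/C=C/C=C(\C)C[C@@H](C)/C=C(C)\C=C\[C@@H]2CC=CC(OC(C)C)O2)C[C@H](O[Si](C)(C)C(C)(C)C)[C@H]1C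
F4 | step 21 | (4S,5S,6R)-4-(tert-butyldimethylsilyloxy)-5-methyl-2-(phenylsulfonyl)-6-[(E)-prop-1-enyl]tetrahydro-2H-pyran (anomer mixture) | C/C=C/[C@H]1OC(S(=O)(=O)c2ccccc2)C[C@H](O[Si](C)(C)C(C)(C)C)[C@H]1C
F5 | step 21 | 2-lithio derivative of the 2-(phenylsulfonyl)oxane | C/C=C/[C@H]1OC([Li])(S(=O)(=O)c2ccccc2)C[C@H](O[Si](C)(C)C(C)(C)C)[C@H]1C
F6 | step 21 | 2-(phenylsulfonyl) derivative of ketone 32 (sulfonyl and acyl both on oxane C-2) | C/C=C/[C@H]1OC(S(=O)(=O)c2ccccc2)(C(=O)/C=C/C=C(\C)C[C@@H](C)/C=C(C)\C=C\[C@@H]2CC=CC(OC(C)C)O2)C[C@H](O[Si](C)(C)C(C)(C)C)[C@H]1C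
F7 | step 14 | 2-[(E)-2-[(2S)-6-isopropoxy-3,6-dihydro-2H-pyran-2-yl]ethenyl]-4,4,5,5-tetramethyl-1,3,2-dioxaborolane | CC1(C)OB(/C=C/[C@@H]2CC=CC(OC(C)C)O2)OC1(C)C
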